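The cyclohexene ring is cut at C4=C5 and at C1–C6 (7-oxabicyclo[4.1.0]hept-4-ene numbering). This frees C5–C6, an unbranched CH–CH unit between the alkene carbon C4 and the fully substituted C1, as acetylene. In one operation a ruthenium carbene stitches acetylene between the vinyl and methylidene ends of an acyclic 1,5-diene (tandem enyne cross-metathesis and ring-closing metathesis) and gives the cyclohexa-1,3-diene. The precursor, 3-hydroxy-2-methylidenehex-5-ene-1,4-diyl dibenzoate, takes the trans C2/C3 oxygens from L-sorbose. The diene bond that becomes C1–C6 is then epoxidised syn to the free C2 hydroxyl, and O-methylation ends the route.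

Key step: step 5

Assumption: 2,3-O-isopropylidene-α-L-sorbofuranose (1) is taken as a catalogue compound; it is the partial hydrolysis product of commercial 2,3:4,6-di-O-isopropylidene-α-L-sorbofuranose.

Step 1
Reactants: 1 2,3-O-isopropylidene-α-L-sorbofuranose
Product: 2 6-deoxy-6-iodo-2,3-O-isopropylidene-α-L-sorbofuranose
Conditions: I2, PPh3, imidazole, THF, 0 °C → rt
Reagents that add atoms: iodine, II
Why: Garegg–Samuelsson (Appel-type) iodination, in which the oxyphosphonium of the unhindered primary C6 hydroxyl is displaced by iodide (SN2), while the neopentyl-like C1 hydroxyl beside the ketal carbon and the secondary C4 hydroxyl should not be displaced; no stereocentre is touched.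

Step 2
Reactants: 2 6-deoxy-6-iodo-2,3-O-isopropylidene-α-L-sorbofuranose
Product: 3 1,4-di-O-benzoyl-6-deoxy-6-iodo-2,3-O-isopropylidene-α-L-sorbofuranose
Conditions: BzCl, pyridine, DMAP (cat.), CH2Cl2, 0 °C → rt
Reagents that add atoms: benzoyl chloride, O=C(Cl)c1ccccc1
Why: DMAP-catalysed acylation of both free hydroxyls should install the two benzoates of the target at once, while O3 stays masked in the acetonide.

Step 3
Reactants: 3 1,4-di-O-benzoyl-6-deoxy-6-iodo-2,3-O-isopropylidene-α-L-sorbofuranose
Product: 5 (3S,4R)-3-hydroxy-2-oxohex-5-ene-1,4-diyl dibenzoate, via C6 alkylzinc iodide 4 (not isolated)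
Conditions: Zn dust (activated), THF/H2O 4:1, ultrasound, 40 °C
Reagents that add atoms: none
Why: Bernet–Vasella reductive fragmentation: zinc inserts into the C6–I bond, β-elimination expels the ring oxygen from C5 to give the terminal alkene, and the ketal alkoxide at C2 collapses to the ketone with loss of acetone, which frees the C3 hydroxyl; C3 and C4 of L-sorbose are carried over unchanged as the (3S,4R) centres.

Step 4
Reactants: 5 (3S,4R)-3-hydroxy-2-oxohex-5-ene-1,4-diyl dibenzoate
Product: 6 (3R,4R)-3-hydroxy-2-methylidenehex-5-ene-1,4-diyl dibenzoate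
Conditions: Zn, CH2Br2, TiCl4 (pre-formed Lombardo reagent), THF/CH2Cl2, 0 °C → rt
Reagents that add atoms: dibromomethane, BrCBr
Why: Takai–Lombardo methylenation: the non-basic zinc/titanium gem-dimetallic methylene reagent should olefinate the ketone but not the benzoates and should not enolise the ketol, so C3 keeps its configuration (the descriptor changes from S to R only because the priority of C2 drops).

Step 5
Reactants: 6 (3R,4R)-3-hydroxy-2-methylidenehex-5-ene-1,4-diyl dibenzoate; 7 acetylene
Product: 8 [(5R,6R)-5-(benzoyloxy)-6-hydroxycyclohexa-1,3-dien-1-yl]methyl benzoate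
Conditions: acetylene (about 0.1 atm in argon, slow stream), second-generation Hoveyda–Grubbs catalyst RuCl2(H2IMes)(=CH-C6H4-2-OiPr) (10 mol %, in portions), CH2Cl2 (0.01 M), 40 °C
Reagents that add atoms: none
Why: The ruthenium carbene should load onto the monosubstituted C5=C6 vinyl group of 6 (the 1,1-disubstituted methylidene is slower) and add acetylene by [2+2] cycloaddition and cycloreversion, which makes the new C=C to the former vinyl CH and leaves a conjugated vinylcarbene on the second acetylene carbon; this carbene then ring-closes onto the 2-methylidene group with loss of ethylene, so both ring bonds to the acetylene carbons form in one catalytic cycle. The closest known reaction type is the tandem intermolecular enyne cross-metathesis and ring-closing metathesis of terminal alkynes with 1,5-dienes to 1,3-cyclohexadienes; acetylene itself is the least tested alkyne partner. The six-membered carbocycle is closed by ring-closing metathesis (ruthenacyclobutane formation and cleavage) with the new trisubstituted C=C endocyclic, and no other ring can compete because direct closure of the 1,5-diene would give a cyclobutene. No stereocentre is created, the trans C5/C6 oxygens come unchanged from L-sorbose, and the symmetric alkyne removes any regiochemical question. The step needs the cis geometry at the new disubstituted alkene, which ring closure selects (the trans isomer can re-enter through secondary metathesis), and it needs ring closure to outrun a second acetylene insertion, which the low acetylene pressure and high dilution are meant to secure.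

Step 6
Reactants: 8 [(5R,6R)-5-(benzoyloxy)-6-hydroxycyclohexa-1,3-dien-1-yl]methyl benzoate
Product: 9 [(1S,2S,3R,6R)-3-(benzoyloxy)-2-hydroxy-7-oxabicyclo[4.1.0]hept-4-en-1-yl]methyl benzoate
Conditions: VO(acac)2 (5 mol %), t-BuOOH (1.2 equiv), CH2Cl2, 0 °C
Reagents that add atoms: tert-butyl hydroperoxide, CC(C)(C)OO
Why: Hydroxyl-directed vanadium-catalysed epoxidation: the vanadate ester of the C6 hydroxyl should deliver oxygen to the adjacent trisubstituted C1=C2 bond on its own face, which sets both epoxide carbons cis to that hydroxyl; the C3=C4 bond is only homoallylic and is deactivated by the allylic benzoate.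

Step 7
Reactants: 9 [(1S,2S,3R,6R)-3-(benzoyloxy)-2-hydroxy-7-oxabicyclo[4.1.0]hept-4-en-1-yl]methyl benzoate
Product: 10 [(1R,2S,3R,6R)-3-(benzoyloxy)-2-methoxy-7-oxabicyclo[4.1.0]hept-4-en-1-yl]methyl benzoate
Conditions: Me3OBF4, 1,8-bis(dimethylamino)naphthalene, 4 Å MS, CH2Cl2, 0 °C → rt
Reagents that add atoms: trimethyloxonium tetrafluoroborate, C[O+](C)C.F[B-](F)(F)F
Why: O-methylation with Meerwein's salt and a non-nucleophilic proton scavenger forms no alkoxide, so neither benzoyl migration from O3 nor Payne rearrangement of the neighbouring epoxide should set in, and no stereocentre changes.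

Compound list
1 | 2,3-O-isopropylidene-α-L-sorbofuranose | OC[C@@]12O[C@@H](CO)[C@@H](O)[C@@H]1OC(C)(C)O2 | starting material
2 | 6-deoxy-6-iodo-2,3-O-isopropylidene-α-L-sorbofuranose | OC[C@@]12O[C@@H](CI)[C@@H](O)[C@@H]1OC(C)(C)O2 | intermediate
3 | 1,4-di-O-benzoyl-6-deoxy-6-iodo-2,3-O-isopropylidene-α-L-sorbofuranose | O=C(OC[C@@]12O[C@@H](CI)[C@@H](OC(=O)c3ccccc3)[C@@H]1OC(C)(C)O2)c1ccccc1 | intermediate
4 | C6 alkylzinc iodide of 3 (1,4-di-O-benzoyl-6-deoxy-6-(iodozincio)-2,3-O-isopropylidene-α-L-sorbofuranose) | O=C(OC[C@@]12O[C@@H](C[Zn]I)[C@@H](OC(=O)c3ccccc3)[C@@H]1OC(C)(C)O2)c1ccccc1 | intermediate (not isolated)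
5 | (3S,4R)-3-hydroxy-2-oxohex-5-ene-1,4-diyl dibenzoate | O[C@H](C(=O)COC(=O)c1ccccc1)[C@H](OC(=O)c1ccccc1)C=C | intermediate
6 | (3R,4R)-3-hydroxy-2-methylidenehex-5-ene-1,4-diyl dibenzoate | O[C@H](C(=C)COC(=O)c1ccccc1)[C@H](OC(=O)c1ccccc1)C=C | intermediate
7 | acetylene | C#C | starting material
8 | [(5R,6R)-5-(benzoyloxy)-6-hydroxycyclohexa-1,3-dien-1-yl]methyl benzoate | O[C@H]1[C@H](OC(=O)c2ccccc2)C=CC=C1COC(=O)c1ccccc1 | intermediate
9 | [(1S,2S,3R,6R)-3-(benzoyloxy)-2-hydroxy-7-oxabicyclo[4.1.0]hept-4-en-1-yl]methyl benzoate | O[C@H]1[C@H](OC(=O)c2ccccc2)C=C[C@H]2O[C@]21COC(=O)c1ccccc1 | intermediate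
10 | [(1R,2S,3R,6R)-3-(benzoyloxy)-2-methoxy-7-oxabicyclo[4.1.0]hept-4-en-1-yl]methyl benzoate | CO[C@H]1[C@H](OC(=O)c2ccccc2)C=C[C@H]2O[C@]21COC(=O)c1ccccc1 | target

Total step count: 7. Longest linear sequence: 7 steps (1 → 10).

Steps most likely to fail

Step 5. Acetylene may bind and insert repeatedly, so that the carbene is deactivated or oligomerises before the vinylcarbene ring-closes; ruthenium hydrides may also isomerise the allylic alcohol and trigger aromatisation by loss of benzoic acid. The fallback sets out from ketone 5, makes the two ring bonds one after the other and comes back at 9. Silylation (TESOTf, 2,6-lutidine, CH2Cl2, −78 °C) should give (3S,4R)-2-oxo-3-[(triethylsilyl)oxy]hex-5-ene-1,4-diyl dibenzoate F1. A Corey–Chaykovsky reaction with the allyl ylide from S-allyltetrahydrothiophenium bromide and KN(SiMe3)2 (THF, −78 °C) should then add to the ketone under Felkin–Anh control (non-chelating silyl ether), so that the new epoxide oxygen is syn to the silyloxy group, and give the vinyl epoxide [(2R,3R)-2-[(1S,2R)-2-(benzoyloxy)-1-[(triethylsilyl)oxy]but-3-en-1-yl]-3-ethenyloxiran-2-yl]methyl benzoate F2; only the isomer with the vinyl group cis to the side chain is carried on. Ring-closing metathesis with the second-generation Grubbs catalyst RuCl2(H2IMes)(PCy3)(=CHPh) (CH2Cl2, 40 °C) should give [(1R,2S,3R,6R)-3-(benzoyloxy)-2-[(triethylsilyl)oxy]-7-oxabicyclo[4.1.0]hept-4-en-1-yl]methyl benzoate F3, and tetrabutylammonium fluoride buffered with acetic acid (THF, 0 °C) should return the route at 9.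

Step 4. Methylenation of the hindered ketone may be slow, and the Lewis-acidic titanium may meanwhile promote benzoyl migration onto the free hydroxyl or retro-aldol cleavage of the ketol. The fallback sets out from 5 and comes back at 6. TBSOTf and 2,6-lutidine (CH2Cl2, −78 °C) should give (3S,4R)-3-[(tert-butyldimethylsilyl)oxy]-2-oxohex-5-ene-1,4-diyl dibenzoate F4. The Tebbe reagent Cp2Ti(CH2)(Cl)AlMe2 (THF/pyridine, −40 → 0 °C), which reacts with ketones well before benzoates, should give (3R,4R)-3-[(tert-butyldimethylsilyl)oxy]-2-methylidenehex-5-ene-1,4-diyl dibenzoate F5, and HF·pyridine (THF, 0 °C) should return 6.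

Step 7. The oxonium salt may alkylate the epoxide oxygen, after which the ring opens with participation of a neighbouring benzoate, or the hindered hydroxyl may be methylated incompletely. The fallback sets out from 8, methylates before the epoxide exists and builds the epoxide through a halohydrin, coming back at 10. Me3OBF4 and 1,8-bis(dimethylamino)naphthalene (CH2Cl2, 0 °C) should give [(5R,6R)-5-(benzoyloxy)-6-methoxycyclohexa-1,3-dien-1-yl]methyl benzoate F6. NBS in THF/H2O (0 °C) should form the bromonium ion on the face anti to the pseudo-axial methoxy group and be opened by water at the tertiary carbon to give [(1S,2S,5R,6S)-5-(benzoyloxy)-2-bromo-1-hydroxy-6-methoxycyclohex-3-en-1-yl]methyl benzoate F7; 1,4-addition across the diene is the competing process. Ag2O (CH2Cl2, rt) should close the epoxide by backside displacement of bromide, which places the oxygen syn to the methoxy group and gives 10.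

Further compounds
F1 | step 5 | (3S,4R)-2-oxo-3-[(triethylsilyl)oxy]hex-5-ene-1,4-diyl dibenzoate | CC[Si](CC)(CC)O[C@H](C(=O)COC(=O)c1ccccc1)[C@H](OC(=O)c1ccccc1)C=C
F2 | step 5 | [(2R,3R)-2-[(1S,2R)-2-(benzoyloxy)-1-[(triethylsilyl)oxy]but-3-en-1-yl]-3-ethenyloxiran-2-yl]methyl benzoate | CC[Si](CC)(CC)O[C@H]([C@]1(COC(=O)c2ccccc2)O[C@@H]1C=C)[C@H](OC(=O)c1ccccc1)C=C
F3 | step 5 | [(1R,2S,3R,6R)-3-(benzoyloxy)-2-[(triethylsilyl)oxy]-7-oxabicyclo[4.1.0]hept-4-en-1-yl]methyl benzoate | CC[Si](CC)(CC)O[C@H]1[C@H](OC(=O)c2ccccc2)C=C[C@H]2O[C@]21COC(=O)c1ccccc1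
F4 | step 4 | (3S,4R)-3-[(tert-butyldimethylsilyl)oxy]-2-oxohex-5-ene-1,4-diyl dibenzoate | CC(C)(C)[Si](C)(C)O[C@H](C(=O)COC(=O)c1ccccc1)[C@H](OC(=O)c1ccccc1)C=C
F5 | step 4 | (3R,4R)-3-[(tert-butyldimethylsilyl)oxy]-2-methylidenehex-5-ene-1,4-diyl dibenzoate | CC(C)(C)[Si](C)(C)O[C@H](C(=C)COC(=O)c1ccccc1)[C@H](OC(=O)c1ccccc1)C=C
F6 | step 7 | [(5R,6R)-5-(benzoyloxy)-6-methoxycyclohexa-1,3-dien-1-yl]methyl benzoate | CO[C@H]1[C@H](OC(=O)c2ccccc2)C=CC=C1COC(=O)c1ccccc1
F7 | step 7 | [(1S,2S,5R,6S)-5-(benzoyloxy)-2-bromo-1-hydroxy-6-methoxycyclohex-3-en-1-yl]methyl benzoate | CO[C@H]1[C@H](OC(=O)c2ccccc2)C=C[C@H](Br)[C@]1(O)COC(=O)c1ccccc1
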